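**Retrosynthetic overview**

- Hierochin B is cut first at the C5 side chain (Heck coupling of a 5-bromide with ethyl acrylate, then ester reduction) and at C3–CH2OH, which is traced back through the carboxylic acid to a nitromethyl group.
- The strategy rests on C2 of the dihydrofuran ring: a benzylic carbon between O1 and C3 that carries the 3,4-dimethoxyphenyl group, so it can be delivered as a one-carbon veratryl sulfonium ylide to the four-atom unit O1–C7a–C3a–C3.
- That unit is a 2-hydroxy-β-nitrostyrene (a vinylogous ortho-quinone methide): the ylide carbon adds to its benzylic carbon (C2–C3) and the phenoxide then displaces the sulfide (O1–C2), a formal [4+1] annulation that sets C2 and C3.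
- The nitrostyrene comes from 5-bromo-2-hydroxy-3-methoxybenzaldehyde and nitromethane; the ylide precursor comes from a C2-symmetric 2,5-dimethylthiolane (hexane-2,5-diol dimesylate plus sodium sulfide) and 3,4-dimethoxybenzyl bromide.
- Ring order: both benzene rings are bought; the dihydrofuran ring is the only ring of the target that is built (step 5), after the thiolane ring of the reagent (step 3).

Key step: step 5

Assumption: the thiolanium benzylide is taken to react on the same face as in its known benzylidene transfer to aldehydes, where the (2R,5R)-sulfide gives (S,S)-stilbene oxide. With the priority change at the new carbon this maps the (2S,5S)-sulfide onto (2S) at C2, so the (2S,5S)-thiolane from (2R,5R)-hexane-2,5-diol is used. If the experiment shows the opposite sense, the (2R,5R)-thiolane from (2S,5S)-hexane-2,5-diol is run through the same steps.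

**Route**

Step 1
Reactants: 1 5-bromo-2-hydroxy-3-methoxybenzaldehyde; 2 nitromethane
Product: 3 (E)-4-bromo-2-methoxy-6-(2-nitrovinyl)phenol
Conditions: MeNO2 (5 equiv), NH4OAc, AcOH, 100 °C
Reagents that add atoms: none
Why: Henry condensation: nitroaldol addition followed by dehydration under NH4OAc/AcOH should give the conjugated (E)-nitroalkene under thermodynamic control, as is usual for salicylaldehydes.

Step 2
Reactants: 4 (2R,5R)-hexane-2,5-diol
Product: 5 (2R,5R)-hexane-2,5-diyl dimethanesulfonate
Conditions: MsCl, Et3N, CH2Cl2, −20 to 0 °C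
Reagents that add atoms: methanesulfonyl chloride, CS(=O)(=O)Cl
Why: O-sulfonylation of both secondary alcohols leaves the C–O bonds and both stereocentres untouched.

Step 3
Reactants: 5 (2R,5R)-hexane-2,5-diyl dimethanesulfonate
Product: 6 (2S,5S)-2,5-dimethylthiolane
Conditions: Na2S·9H2O, DMSO, rt; distillation
Reagents that add atoms: sodium sulfide, [Na+].[Na+].[S-2]
Why: double SN2 displacement by sulfide, the second a 5-exo-tet closure, inverts both carbinol carbons, so the (R,R)-dimesylate should give the (S,S)-thiolane.

Step 4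
Reactants: 6 (2S,5S)-2,5-dimethylthiolane; 7 3,4-dimethoxybenzyl bromide
Product: 8 (2S,5S)-1-(3,4-dimethoxybenzyl)-2,5-dimethylthiolanium bromide
Conditions: acetone, rt, dark; salt filtered off
Reagents that add atoms: none
Why: S-alkylation of the sulfide by a very reactive benzylic bromide; the two lone pairs of the C2-symmetric thiolane are homotopic, so only one salt can form, and its precipitation from acetone should pull the reversible alkylation forward.

Step 5
Reactants: 3 (E)-4-bromo-2-methoxy-6-(2-nitrovinyl)phenol; 8 (2S,5S)-1-(3,4-dimethoxybenzyl)-2,5-dimethylthiolanium bromide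
Product: 11 (2S,3R)-5-bromo-2-(3,4-dimethoxyphenyl)-7-methoxy-3-(nitromethyl)-2,3-dihydrobenzofuran (trans), via sulfonium ylide 9 (not isolated), via nitronate betaine 10 (not isolated)
Conditions: Cs2CO3 (3 equiv), MeCN/CH2Cl2, −20 °C to rt; aq. NH4Cl
Reagents that add atoms: none
Why: Cs2CO3 turns 3 into its phenoxide and 8 into the semi-stabilised benzylide 9, whose carbon adds to the benzylic (β) carbon of the nitroalkene to give betaine 10 (C2–C3), after which the phenoxide oxygen displaces the thiolane from the ylide-derived carbon with inversion (O1–C2). The closest known reaction type is the formal [4+1] annulation of carbonyl-stabilised sulfonium ylides with 2-(2-nitrovinyl)phenols and with ortho-quinone methides; the ylide used here is of the benzylic kind familiar from sulfide-mediated epoxidation, aziridination and cyclopropanation. The dihydrofuran ring closes in the 5-exo-tet mode. C3 is set relative to C2 in the conjugate addition: the open transition state leading to the anti betaine keeps the veratryl group away from the nitrovinyl arm and should give the 2,3-trans ring after invertive closure. C2 is set by the C2-symmetric thiolane, which forms a single ylide with one face screened by the methyl group syn to the benzylidene carbon, the (2S,5S) antipode being chosen on the analogy stated in the assumption. The step needs closure through the phenoxide and not through the nitronate (O- or C-alkylation), and no benzyl transfer from 8 to the phenoxide: in 10 the phenoxide oxygen is placed for 5-exo-tet attack and is the better nucleophile, and low temperature with slow heterogeneous ylide generation should keep intermolecular benzyl transfer behind.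

Step 6
Reactants: 11 (2S,3R)-5-bromo-2-(3,4-dimethoxyphenyl)-7-methoxy-3-(nitromethyl)-2,3-dihydrobenzofuran
Product: 12 (2S,3S)-5-bromo-2-(3,4-dimethoxyphenyl)-7-methoxy-2,3-dihydrobenzofuran-3-carboxylic acid (trans)
Conditions: NaNO2, AcOH, DMSO, 35 °C
Reagents that add atoms: sodium nitrite, [Na+].[O-]N=O; water, O
Why: Nef-type oxidation of a primary nitroalkane with nitrite in acetic acid (α-nitrosation, then loss of nitrite and hydrolysis) should deliver the carboxylic acid; the medium is only weakly acidic, so C3 and the benzylic ether at C2 keep their configuration (the C3 descriptor changes from R to S by priority only).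

Step 7
Reactants: 12 (2S,3S)-5-bromo-2-(3,4-dimethoxyphenyl)-7-methoxy-2,3-dihydrobenzofuran-3-carboxylic acid
Product: 13 [(2S,3R)-5-bromo-2-(3,4-dimethoxyphenyl)-7-methoxy-2,3-dihydrobenzofuran-3-yl]methanol
Conditions: BH3·THF, THF, 0 °C to rt; MeOH
Reagents that add atoms: none
Why: borane reduction of the carboxylic acid by way of its acyloxyborane leaves the aryl bromide and aryl ethers alone and does not touch C2 or C3.

Step 8
Reactants: 13 [(2S,3R)-5-bromo-2-(3,4-dimethoxyphenyl)-7-methoxy-2,3-dihydrobenzofuran-3-yl]methanol; 14 ethyl acrylate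
Product: 15 ethyl (E)-3-[(2S,3R)-2-(3,4-dimethoxyphenyl)-3-(hydroxymethyl)-7-methoxy-2,3-dihydrobenzofuran-5-yl]prop-2-enoate
Conditions: Pd(OAc)2 (5 mol%), P(o-tol)3, Et3N, DMF, 100 °C
Reagents that add atoms: none
Why: Mizoroki–Heck reaction: oxidative addition of the electron-rich aryl bromide, syn carbopalladation of the acrylate and syn β-hydride elimination should give the (E)-enoate, and the free primary alcohol and both stereocentres are inert to Et3N at this temperature.

Step 9
Reactants: 15 ethyl (E)-3-[(2S,3R)-2-(3,4-dimethoxyphenyl)-3-(hydroxymethyl)-7-methoxy-2,3-dihydrobenzofuran-5-yl]prop-2-enoate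
Product: 16 hierochin B, (E)-3-[(2S,3R)-2-(3,4-dimethoxyphenyl)-3-(hydroxymethyl)-7-methoxy-2,3-dihydrobenzofuran-5-yl]prop-2-en-1-ol
Conditions: DIBAL-H (4 equiv), CH2Cl2, −78 °C; Rochelle salt
Reagents that add atoms: none
Why: DIBAL-H reduces the conjugated ester in the 1,2 sense to the allylic alcohol at low temperature, one equivalent being consumed by the free hydroxyl; the E alkene and both stereocentres stay as they are.

**Compound list**

1 | 5-bromo-2-hydroxy-3-methoxybenzaldehyde | COc1cc(Br)cc(C=O)c1O | starting material
2 | nitromethane | C[N+](=O)[O-] | starting material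
3 | (E)-4-bromo-2-methoxy-6-(2-nitrovinyl)phenol | COc1cc(Br)cc(/C=C/[N+](=O)[O-])c1O | intermediate
4 | (2R,5R)-hexane-2,5-diol | C[C@@H](O)CC[C@@H](C)O | starting material
5 | (2R,5R)-hexane-2,5-diyl dimethanesulfonate | C[C@@H](OS(C)(=O)=O)CC[C@@H](C)OS(C)(=O)=O | intermediate
6 | (2S,5S)-2,5-dimethylthiolane | C[C@H]1CC[C@H](C)S1 | intermediate
7 | 3,4-dimethoxybenzyl bromide | COc1ccc(CBr)cc1OC | starting material
8 | (2S,5S)-1-(3,4-dimethoxybenzyl)-2,5-dimethylthiolanium bromide | COc1ccc(C[S+]2[C@@H](C)CC[C@@H]2C)cc1OC.[Br-] | intermediate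
9 | sulfonium ylide: (2S,5S)-2,5-dimethylthiolanium 3,4-dimethoxybenzylide | COc1ccc([CH-][S+]2[C@@H](C)CC[C@@H]2C)cc1OC | intermediate (not isolated)
10 | nitronate betaine: caesium salt of the anti phenoxide–nitronate carrying the (2S,5S)-2,5-dimethylthiolanium group on the veratrylic carbon | COc1ccc([C@@H]([C@@H](C=[N+]([O-])[O-])c2cc(Br)cc(OC)c2[O-])[S+]2[C@@H](C)CC[C@@H]2C)cc1OC.[Cs+] | intermediate (not isolated)
11 | (2S,3R)-5-bromo-2-(3,4-dimethoxyphenyl)-7-methoxy-3-(nitromethyl)-2,3-dihydrobenzofuran | COc1ccc([C@H]2Oc3c(OC)cc(Br)cc3[C@@H]2C[N+](=O)[O-])cc1OC | intermediate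
12 | (2S,3S)-5-bromo-2-(3,4-dimethoxyphenyl)-7-methoxy-2,3-dihydrobenzofuran-3-carboxylic acid | COc1ccc([C@H]2Oc3c(OC)cc(Br)cc3[C@@H]2C(=O)O)cc1OC | intermediate
13 | [(2S,3R)-5-bromo-2-(3,4-dimethoxyphenyl)-7-methoxy-2,3-dihydrobenzofuran-3-yl]methanol | COc1ccc([C@H]2Oc3c(OC)cc(Br)cc3[C@@H]2CO)cc1OC | intermediate
14 | ethyl acrylate | C=CC(=O)OCC | starting material
15 | ethyl (E)-3-[(2S,3R)-2-(3,4-dimethoxyphenyl)-3-(hydroxymethyl)-7-methoxy-2,3-dihydrobenzofuran-5-yl]prop-2-enoate | COc1ccc([C@H]2Oc3c(OC)cc(/C=C/C(=O)OCC)cc3[C@@H]2CO)cc1OC | intermediate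
16 | hierochin B | COc1ccc([C@H]2Oc3c(OC)cc(/C=C/CO)cc3[C@@H]2CO)cc1OC | target

**Step count and risks**

Total steps: 9. Longest linear sequence: 8 steps (4 → 5 → 6 → 8 → 11 → 12 → 13 → 15 → 16).

Steps most likely to fail:

1. Step 5. What may go wrong: benzyl transfer from the sulfonium salt to the phenoxide oxygen, closure of the betaine through the nitronate in place of the phenoxide, or weak face control at the ylide carbon. Fallback, setting out from 3 and 7 and coming back at 12: the C2–C3 bond is made by carbenoid C–H insertion instead.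
   - Phenol 3 is O-alkylated with 7 (K2CO3, DMF) to the nitrostyrene ether F1.
   - Conjugate reduction (NaBH4, THF/MeOH, 0 °C) gives the nitroalkane F2.
   - NaNO2/AcOH in DMSO gives the arylacetic acid F3.
   - MeI/K2CO3 gives the methyl ester F4.
   - Regitz diazo transfer (4-acetamidobenzenesulfonyl azide, DBU, MeCN) gives the aryldiazoacetate F5.
   - A chiral dirhodium tetracarboxylate (Rh2(S-PTTL)4 or its mirror image, whichever gives the 2S series; toluene, −60 °C) inserts the carbenoid into the veratrylic C–H bond to give the cis ester F6.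
   - NaOMe/MeOH then epimerises C3 to trans and aqueous NaOH saponifies, which returns the route to acid 12.

2. Step 4. What may go wrong: slow alkylation of the hindered thiolane, with bromide returning the salt to 6 and 7 or 7 being lost by solvolysis, so that no pure salt is obtained. Fallback, setting out from 6 and coming back at 11: 6 is alkylated by 3,4-dimethoxybenzyl alcohol under HBF4·OEt2 (CH2Cl2, 0 °C), which gives the tetrafluoroborate salt F7 with a non-nucleophilic counter-ion. F7 takes the place of 8 in step 5 and leads to 11.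

3. Step 6. What may go wrong: nitrosation of the electron-rich rings or stalling before the acid stage. Fallback, setting out from 11 and coming back at 13: a reductive Nef reaction at the aldehyde level. Compound 11 is converted into its nitronate (NaOMe, MeOH) and treated with buffered aqueous TiCl3 (NH4OAc) to give the aldehyde F8, which is reduced at once with NaBH4 (MeOH, 0 °C) to 13, bypassing 12.

**Further compounds**

F1 | step 5 | (E)-5-bromo-2-[(3,4-dimethoxybenzyl)oxy]-1-methoxy-3-(2-nitrovinyl)benzene | COc1ccc(COc2c(OC)cc(Br)cc2/C=C/[N+](=O)[O-])cc1OC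
F2 | step 5 | 5-bromo-2-[(3,4-dimethoxybenzyl)oxy]-1-methoxy-3-(2-nitroethyl)benzene | COc1ccc(COc2c(OC)cc(Br)cc2CC[N+](=O)[O-])cc1OC
F3 | step 5 | 2-{5-bromo-2-[(3,4-dimethoxybenzyl)oxy]-3-methoxyphenyl}acetic acid | COc1ccc(COc2c(OC)cc(Br)cc2CC(=O)O)cc1OC
F4 | step 5 | methyl 2-{5-bromo-2-[(3,4-dimethoxybenzyl)oxy]-3-methoxyphenyl}acetate | COc1ccc(COc2c(OC)cc(Br)cc2CC(=O)OC)cc1OC
F5 | step 5 | methyl 2-{5-bromo-2-[(3,4-dimethoxybenzyl)oxy]-3-methoxyphenyl}-2-diazoacetate | COc1ccc(COc2c(OC)cc(Br)cc2C(=[N+]=[N-])C(=O)OC)cc1OC
F6 | step 5 | methyl (2S,3R)-5-bromo-2-(3,4-dimethoxyphenyl)-7-methoxy-2,3-dihydrobenzofuran-3-carboxylate (cis) | COc1ccc([C@H]2Oc3c(OC)cc(Br)cc3[C@H]2C(=O)OC)cc1OC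
F7 | step 4 | (2S,5S)-1-(3,4-dimethoxybenzyl)-2,5-dimethylthiolanium tetrafluoroborate | COc1ccc(C[S+]2[C@@H](C)CC[C@@H]2C)cc1OC.F[B-](F)(F)F
F8 | step 6 | (2S,3S)-5-bromo-2-(3,4-dimethoxyphenyl)-7-methoxy-2,3-dihydrobenzofuran-3-carbaldehyde | COc1ccc([C@H]2Oc3c(OC)cc(Br)cc3[C@@H]2C=O)cc1OC
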